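The cycloheptene ring is disconnected at C5–C6 (azulene numbering). Once C4 is taken back to a ketone, the C6=C7 alkene lies β,γ to it and C5 becomes the methyl group of an acetyl substituent on C3a, so C5–C6 can be made by palladium-catalysed coupling of a methyl ketone enolate with a (Z)-alkenyl bromide. That single operation closes the seven-membered ring onto a finished cyclopentane, trans-fused, and leaves the trisubstituted alkene exactly where the target has it. The precursor is a cyclopentane bearing acetyl at C3a and (Z)-3-bromobut-2-enyl at the quaternary C8a, with the C1 ketone as dioxolane and the C3 tertiary alcohol as triethylsilyl ether.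

Key step: step 11

Numbering: azulene locants (C1, C2, C3, C3a, C4–C8, C8a) are used for the ring carbons of every intermediate in the Why lines, also before the seven-membered ring exists.
Assumption: compounds 8 and 24 are bought as drawn (geometrically pure Z bromide, silyl-protected acid), and the lipase is taken to acylate the R alcohol, as its usual selectivity for secondary alcohols predicts.

Step 1
Reactants: 1 1-(furan-2-yl)ethanol
Product: 3 rac-4-hydroxy-2-methylcyclopent-2-en-1-one, via trans-4-hydroxy-5-methylcyclopent-2-en-1-one 2 (not isolated)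
Conditions: ZnCl2, dioxane/H2O, reflux; then phosphate buffer (pH 8), 60 °C
Reagents that add atoms: water, O
Why: The Piancatelli rearrangement (ionisation of the furylcarbinol, water addition at furan C5, ring opening, conrotatory 4π-electrocyclisation) should give the trans-4-hydroxy-5-methyl enone, which mild base isomerises by hydration–elimination to the more stable 2-methyl enone, obtained racemic.

Step 2
Reactants: 3 rac-4-hydroxy-2-methylcyclopent-2-en-1-one
Product: 4 (1R)-3-methyl-4-oxocyclopent-2-en-1-yl acetate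
Conditions: Novozym 435 (CAL-B), vinyl acetate, MTBE, 25 °C, to about half conversion
Reagents that add atoms: vinyl acetate, C=COC(C)=O
Why: Lipase-catalysed kinetic resolution by irreversible transesterification should acylate the R alcohol selectively, so separation of the acetate from the unreacted S alcohol fixes the oxygen-bearing stereocentre (the later C3) as R.

Step 3
Reactants: 4 (1R)-3-methyl-4-oxocyclopent-2-en-1-yl acetate
Product: 6 (4R)-4-[(tert-butyldimethylsilyl)oxy]-2-methylcyclopent-2-en-1-one, via (4R)-4-hydroxy-2-methylcyclopent-2-en-1-one 5 (not isolated)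
Conditions: Novozym 435, MeOH, MTBE, 30 °C; filter, concentrate; TBSCl, imidazole, DMF, 0 °C→rt
Reagents that add atoms: tert-butyldimethylsilyl chloride, CC(C)(C)[Si](C)(C)Cl
Why: Enzymatic methanolysis removes the acetate under neutral conditions (a chemical base would cause E1cB loss of acetate) with a second enantioselection by the same lipase, and imidazole-promoted silylation then caps the sensitive hydroxy enone without touching the stereocentre.

Step 4
Reactants: 6 (4R)-4-[(tert-butyldimethylsilyl)oxy]-2-methylcyclopent-2-en-1-one; 7 2-methyl-1,3-dithiane; 8 (Z)-1,3-dibromobut-2-ene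
Product: 11 (2R,3R,4R)-2-[(2Z)-3-bromobut-2-en-1-yl]-4-[(tert-butyldimethylsilyl)oxy]-2-methyl-3-(2-methyl-1,3-dithian-2-yl)cyclopentan-1-one, via 2-lithio-2-methyl-1,3-dithiane 9 (not isolated), via lithium enolate 10 (not isolated)
Conditions: 7, n-BuLi, THF, −20 °C; HMPA, −78 °C; 6; then 8, −78→−30 °C
Reagents that add atoms: none
Why: In this tandem Michael addition–enolate alkylation the dithianyl anion should add 1,4 in THF/HMPA anti to the silyloxy group (setting C3a), and the tetrasubstituted lithium enolate is then C-allylated by the allylic bromide (the vinylic bromide is inert to SN2) anti to the new C3a substituent, which sets the quaternary C8a with the bromobutenyl chain trans to the masked acetyl group.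

Step 5
Reactants: 11 (2R,3R,4R)-2-[(2Z)-3-bromobut-2-en-1-yl]-4-[(tert-butyldimethylsilyl)oxy]-2-methyl-3-(2-methyl-1,3-dithian-2-yl)cyclopentan-1-one
Product: 12 (6R,7R,8R)-6-[(2Z)-3-bromobut-2-en-1-yl]-8-[(tert-butyldimethylsilyl)oxy]-6-methyl-7-(2-methyl-1,3-dithian-2-yl)-1,4-dioxaspiro[4.4]nonane
Conditions: (TMSOCH2)2, TMSOTf (cat.), CH2Cl2, −78→−20 °C; pyridine quench
Reagents that add atoms: 1,2-bis(trimethylsilyloxy)ethane, C[Si](C)(C)OCCO[Si](C)(C)C
Why: Noyori ketalisation is aprotic and runs cold, so the hindered C1 ketone beside the quaternary carbon should be masked without β-elimination of the silyloxy group and without loss of the TBS ether or the dithiane.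

Step 6
Reactants: 12 (6R,7R,8R)-6-[(2Z)-3-bromobut-2-en-1-yl]-8-[(tert-butyldimethylsilyl)oxy]-6-methyl-7-(2-methyl-1,3-dithian-2-yl)-1,4-dioxaspiro[4.4]nonane
Product: 13 (7R,8R,9R)-9-[(2Z)-3-bromobut-2-en-1-yl]-9-methyl-8-(2-methyl-1,3-dithian-2-yl)-1,4-dioxaspiro[4.4]nonan-7-ol
Conditions: TBAF, AcOH, THF, 0 °C→rt
Reagents that add atoms: none
Why: Fluoride cleaves the secondary TBS ether, the acetic acid buffer keeps the medium from eliminating HBr from the bromoalkene, and the dioxolane and dithiane are inert.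

Step 7
Reactants: 13 (7R,8R,9R)-9-[(2Z)-3-bromobut-2-en-1-yl]-9-methyl-8-(2-methyl-1,3-dithian-2-yl)-1,4-dioxaspiro[4.4]nonan-7-ol
Product: 14 (8R,9R)-9-[(2Z)-3-bromobut-2-en-1-yl]-9-methyl-8-(2-methyl-1,3-dithian-2-yl)-1,4-dioxaspiro[4.4]nonan-7-one
Conditions: (COCl)2, DMSO, CH2Cl2, −78 °C; Et3N, −78→−30 °C
Reagents that add atoms: none
Why: Swern oxidation should give the C3 ketone at low temperature without oxidising the dithiane sulfurs, and the brief exposure to triethylamine is too mild to epimerise C3a or to open the β-ketal by elimination.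

Step 8
Reactants: 14 (8R,9R)-9-[(2Z)-3-bromobut-2-en-1-yl]-9-methyl-8-(2-methyl-1,3-dithian-2-yl)-1,4-dioxaspiro[4.4]nonan-7-one; 15 isopropylmagnesium chloride
Product: 17 (7R,8R,9R)-9-[(2Z)-3-bromobut-2-en-1-yl]-9-methyl-8-(2-methyl-1,3-dithian-2-yl)-7-(propan-2-yl)-1,4-dioxaspiro[4.4]nonan-7-ol, via isopropylcerium dichloride 16 (not isolated)
Conditions: 15, anhydrous CeCl3, THF, −78 °C; then 14, −78→−40 °C; aq. NH4Cl
Reagents that add atoms: none
Why: Organocerium 1,2-addition should suppress enolisation and β-hydride reduction of the hindered ketone, and attack from the face opposite the bulky dithianyl group on C3a sets C3 as R, with the isopropyl group cis to H3a and the hydroxyl cis to the C3a substituent.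

Step 9
Reactants: 17 (7R,8R,9R)-9-[(2Z)-3-bromobut-2-en-1-yl]-9-methyl-8-(2-methyl-1,3-dithian-2-yl)-7-(propan-2-yl)-1,4-dioxaspiro[4.4]nonan-7-ol
Product: 18 {[(7R,8R,9R)-9-[(2Z)-3-bromobut-2-en-1-yl]-9-methyl-8-(2-methyl-1,3-dithian-2-yl)-7-(propan-2-yl)-1,4-dioxaspiro[4.4]nonan-7-yl]oxy}triethylsilane
Conditions: TESOTf, 2,6-lutidine, CH2Cl2, −78→0 °C
Reagents that add atoms: triethylsilyl trifluoromethanesulfonate, CC[Si](CC)(CC)OS(=O)(=O)C(F)(F)F
Why: The silyl triflate is electrophilic enough to silylate the hindered tertiary alcohol, the ketone-derived dioxolane survives at low temperature, and the ether later prevents retro-aldol cleavage under the basic ring closure.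

Step 10
Reactants: 18 {[(7R,8R,9R)-9-[(2Z)-3-bromobut-2-en-1-yl]-9-methyl-8-(2-methyl-1,3-dithian-2-yl)-7-(propan-2-yl)-1,4-dioxaspiro[4.4]nonan-7-yl]oxy}triethylsilane
Product: 19 1-[(6R,7R,8R)-6-[(2Z)-3-bromobut-2-en-1-yl]-6-methyl-8-(propan-2-yl)-8-[(triethylsilyl)oxy]-1,4-dioxaspiro[4.4]nonan-7-yl]ethan-1-one
Conditions: Hg(ClO4)2, CaCO3, THF/H2O (5:1), 0 °C
Reagents that add atoms: water, O
Why: Thiophilic Hg(II)-assisted hydrolysis buffered by CaCO3 should unmask the acetyl group under near-neutral conditions that leave the silyl ether, the dioxolane, the bromoalkene and the C3a stereocentre untouched.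

Step 11
Reactants: 19 1-[(6R,7R,8R)-6-[(2Z)-3-bromobut-2-en-1-yl]-6-methyl-8-(propan-2-yl)-8-[(triethylsilyl)oxy]-1,4-dioxaspiro[4.4]nonan-7-yl]ethan-1-one
Product: 22 (3R,3aR,8aR)-6,8a-dimethyl-3-(propan-2-yl)-3-[(triethylsilyl)oxy]-3,3a,8,8a-tetrahydro-2H-spiro[azulene-1,2'-[1,3]dioxolan]-4(5H)-one, via terminal lithium enolate 20 (not isolated), via lithium dienolate 21 (not isolated)
Conditions: LiHMDS (2.2 equiv), THF, −78 °C; Pd(Pt-Bu3)2 (10 mol %), THF/toluene, 0.005 M, −78→45 °C; AcOH, −78 °C
Reagents that add atoms: none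
Why: Complete kinetic deprotonation of the acetyl methyl gives enolate 20, Pd(0) inserts into the C6–Br bond with retention of the Z geometry, the enolate replaces bromide on palladium and binds through C5, and C–C reductive elimination forms C5–C6. The closest known reaction type is the palladium-catalysed intramolecular α-alkenylation of ketone enolates with tethered alkenyl halides, well established for five- and six-membered rings and applied here to a seven-membered one. The cycloheptenone ring closes by reductive elimination from an eight-membered palladacycle in which palladium bridges C5 and C6, not by addition to an alkene, so both alkene carbons end inside the new ring (endo alkene) and the ring is trans-fused to the cyclopentane. No stereocentre is created: C3, C3a and C8a pass through unchanged and the alkene geometry is that of the bromide, which places C5 cis to C8 as the ring requires. The step needs enolisation at the methyl and not at C3a–H, since a C3a enolate would expel the C3 silyloxy group; this is secured by the hindered amide base at −78 °C and by C3a lying between two fully substituted carbons. It also needs no enolate at C2 (C1 is a ketal), no intermolecular coupling (high dilution) and no drift of the alkene into conjugation (the more acidic product is held as dienolate 21 by the second equivalent of base and protonated at C5 by the cold acetic acid quench).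

Step 12
Reactants: 22 (3R,3aR,8aR)-6,8a-dimethyl-3-(propan-2-yl)-3-[(triethylsilyl)oxy]-3,3a,8,8a-tetrahydro-2H-spiro[azulene-1,2'-[1,3]dioxolan]-4(5H)-one
Product: 23 (3R,3aS,4S,8aR)-6,8a-dimethyl-3-(propan-2-yl)-3-[(triethylsilyl)oxy]-3,3a,4,5,8,8a-hexahydro-2H-spiro[azulene-1,2'-[1,3]dioxolan]-4-ol
Conditions: SmI2, H2O, Et3N, THF, 0 °C
Reagents that add atoms: none
Why: Electron-transfer (ketyl) reduction should follow product stability and place the oxygen pseudo-equatorial on the chair-like cycloheptene, cis to H3a and anti to the axial C8a methyl, which is the 4S alcohol, whereas a small hydride would be expected to attack anti to the C8a methyl and the silyloxy group and give the 4-epimer.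

Step 13
Reactants: 23 (3R,3aS,4S,8aR)-6,8a-dimethyl-3-(propan-2-yl)-3-[(triethylsilyl)oxy]-3,3a,4,5,8,8a-hexahydro-2H-spiro[azulene-1,2'-[1,3]dioxolan]-4-ol; 24 4-[(tert-butyldimethylsilyl)oxy]benzoic acid
Product: 26 (3R,3aS,4S,8aR)-6,8a-dimethyl-3-(propan-2-yl)-3-[(triethylsilyl)oxy]-3,3a,4,5,8,8a-hexahydro-2H-spiro[azulene-1,2'-[1,3]dioxolan]-4-yl 4-[(tert-butyldimethylsilyl)oxy]benzoate, via mixed 2,4,6-trichlorobenzoic anhydride 25 (not isolated)
Conditions: 24, 2,4,6-Cl3C6H2COCl, Et3N, THF, rt; then 23, DMAP, toluene, rt→60 °C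
Reagents that add atoms: none
Why: In the Yamaguchi esterification DMAP transfers the aroyl group from the unhindered carbonyl of the mixed anhydride to the only free hydroxyl, with retention at C4 because the C4–O bond is not broken.

Step 14
Reactants: 26 (3R,3aS,4S,8aR)-6,8a-dimethyl-3-(propan-2-yl)-3-[(triethylsilyl)oxy]-3,3a,4,5,8,8a-hexahydro-2H-spiro[azulene-1,2'-[1,3]dioxolan]-4-yl 4-[(tert-butyldimethylsilyl)oxy]benzoate
Product: 27 (3R,3aS,4S,8aR)-3-hydroxy-6,8a-dimethyl-1-oxo-3-(propan-2-yl)-1,2,3,3a,4,5,8,8a-octahydroazulen-4-yl 4-hydroxybenzoate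
Conditions: 48% aq. HF, MeCN, 0 °C→rt
Reagents that add atoms: water, O
Why: Aqueous HF should cleave both silyl ethers through Si–F bond formation and hydrolyse the dioxolane in one global deprotection, while the hindered benzoate, the alkene and the tertiary β-hydroxy ketone tolerate the mild, cold acid.

Compound list
1 | 1-(furan-2-yl)ethanol (racemic) | CC(O)c1ccco1 | starting material
2 | trans-4-hydroxy-5-methylcyclopent-2-en-1-one (racemic, one enantiomer drawn) | O=C1C=C[C@@H](O)[C@@H]1C | intermediate (not isolated)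
3 | rac-4-hydroxy-2-methylcyclopent-2-en-1-one | CC1=CC(O)CC1=O | intermediate
4 | (1R)-3-methyl-4-oxocyclopent-2-en-1-yl acetate | O=C1C(C)=C[C@H](OC(C)=O)C1 | intermediate
5 | (4R)-4-hydroxy-2-methylcyclopent-2-en-1-one | O=C1C(C)=C[C@H](O)C1 | intermediate (not isolated)
6 | (4R)-4-[(tert-butyldimethylsilyl)oxy]-2-methylcyclopent-2-en-1-one | O=C1C(C)=C[C@H](O[Si](C)(C)C(C)(C)C)C1 | intermediate
7 | 2-methyl-1,3-dithiane | CC1SCCCS1 | starting material
8 | (Z)-1,3-dibromobut-2-ene (Br cis to CH2Br) | C/C(Br)=C/CBr | starting material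
9 | 2-lithio-2-methyl-1,3-dithiane | [Li]C1(C)SCCCS1 | intermediate (not isolated)
10 | lithium (3R,4R)-4-[(tert-butyldimethylsilyl)oxy]-2-methyl-3-(2-methyl-1,3-dithian-2-yl)cyclopent-1-en-1-olate (dithianyl trans to OTBS) | [Li]OC1=C(C)[C@@H](C2(C)SCCCS2)[C@H](O[Si](C)(C)C(C)(C)C)C1 | intermediate (not isolated)
11 | (2R,3R,4R)-2-[(2Z)-3-bromobut-2-en-1-yl]-4-[(tert-butyldimethylsilyl)oxy]-2-methyl-3-(2-methyl-1,3-dithian-2-yl)cyclopentan-1-one (bromobutenyl trans to dithianyl, dithianyl trans to OTBS) | C/C(Br)=C/C[C@@]1(C)C(=O)C[C@@H](O[Si](C)(C)C(C)(C)C)[C@@H]1C2(C)SCCCS2 | intermediate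
12 | (6R,7R,8R)-6-[(2Z)-3-bromobut-2-en-1-yl]-8-[(tert-butyldimethylsilyl)oxy]-6-methyl-7-(2-methyl-1,3-dithian-2-yl)-1,4-dioxaspiro[4.4]nonane (C1 dioxolane of 11) | C/C(Br)=C/C[C@@]1(C)C2(OCCO2)C[C@@H](O[Si](C)(C)C(C)(C)C)[C@@H]1C3(C)SCCCS3 | intermediate
13 | (7R,8R,9R)-9-[(2Z)-3-bromobut-2-en-1-yl]-9-methyl-8-(2-methyl-1,3-dithian-2-yl)-1,4-dioxaspiro[4.4]nonan-7-ol | C/C(Br)=C/C[C@@]1(C)C2(OCCO2)C[C@@H](O)[C@@H]1C3(C)SCCCS3 | intermediate
14 | (8R,9R)-9-[(2Z)-3-bromobut-2-en-1-yl]-9-methyl-8-(2-methyl-1,3-dithian-2-yl)-1,4-dioxaspiro[4.4]nonan-7-one | C/C(Br)=C/C[C@@]1(C)C2(OCCO2)CC(=O)[C@@H]1C3(C)SCCCS3 | intermediate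
15 | isopropylmagnesium chloride | CC(C)[Mg]Cl | starting material
16 | isopropylcerium dichloride | CC(C)[Ce](Cl)Cl | intermediate (not isolated)
17 | (7R,8R,9R)-9-[(2Z)-3-bromobut-2-en-1-yl]-9-methyl-8-(2-methyl-1,3-dithian-2-yl)-7-(propan-2-yl)-1,4-dioxaspiro[4.4]nonan-7-ol (OH cis to dithianyl) | C/C(Br)=C/C[C@@]1(C)C2(OCCO2)C[C@@](O)(C(C)C)[C@@H]1C3(C)SCCCS3 | intermediate
18 | triethylsilyl ether of 17 | C/C(Br)=C/C[C@@]1(C)C2(OCCO2)C[C@@](O[Si](CC)(CC)CC)(C(C)C)[C@@H]1C3(C)SCCCS3 | intermediate
19 | 1-[(6R,7R,8R)-6-[(2Z)-3-bromobut-2-en-1-yl]-6-methyl-8-(propan-2-yl)-8-[(triethylsilyl)oxy]-1,4-dioxaspiro[4.4]nonan-7-yl]ethan-1-one (precursor of the key step) | C/C(Br)=C/C[C@@]1(C)C2(OCCO2)C[C@@](O[Si](CC)(CC)CC)(C(C)C)[C@@H]1C(C)=O | intermediate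
20 | terminal lithium enolate of 19 | C/C(Br)=C/C[C@@]1(C)C2(OCCO2)C[C@@](O[Si](CC)(CC)CC)(C(C)C)[C@@H]1C(=C)O[Li] | intermediate (not isolated)
21 | lithium C4=C5 dienolate of 22 | CC1=CC[C@@]2(C)C3(OCCO3)C[C@@](O[Si](CC)(CC)CC)(C(C)C)[C@@H]2C(O[Li])=C1 | intermediate (not isolated)
22 | (3R,3aR,8aR)-6,8a-dimethyl-3-(propan-2-yl)-3-[(triethylsilyl)oxy]-3,3a,8,8a-tetrahydro-2H-spiro[azulene-1,2'-[1,3]dioxolan]-4(5H)-one (trans-fused, C6=C7 alkene; product of the key step) | CC1=CC[C@@]2(C)C3(OCCO3)C[C@@](O[Si](CC)(CC)CC)(C(C)C)[C@@H]2C(=O)C1 | intermediate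
23 | (3R,3aS,4S,8aR)-6,8a-dimethyl-3-(propan-2-yl)-3-[(triethylsilyl)oxy]-3,3a,4,5,8,8a-hexahydro-2H-spiro[azulene-1,2'-[1,3]dioxolan]-4-ol (4-OH cis to H3a) | CC1=CC[C@@]2(C)C3(OCCO3)C[C@@](O[Si](CC)(CC)CC)(C(C)C)[C@@H]2[C@@H](O)C1 | intermediate
24 | 4-[(tert-butyldimethylsilyl)oxy]benzoic acid | CC(C)(C)[Si](C)(C)Oc1ccc(cc1)C(O)=O | starting material
25 | 4-[(tert-butyldimethylsilyl)oxy]benzoic 2,4,6-trichlorobenzoic anhydride | CC(C)(C)[Si](C)(C)Oc1ccc(cc1)C(=O)OC(=O)c1c(Cl)cc(Cl)cc1Cl | intermediate (not isolated)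
26 | (3R,3aS,4S,8aR)-6,8a-dimethyl-3-(propan-2-yl)-3-[(triethylsilyl)oxy]-3,3a,4,5,8,8a-hexahydro-2H-spiro[azulene-1,2'-[1,3]dioxolan]-4-yl 4-[(tert-butyldimethylsilyl)oxy]benzoate | CC1=CC[C@@]2(C)C3(OCCO3)C[C@@](O[Si](CC)(CC)CC)(C(C)C)[C@@H]2[C@@H](OC(=O)c2ccc(O[Si](C)(C)C(C)(C)C)cc2)C1 | intermediate
27 | (3R,3aS,4S,8aR)-3-hydroxy-6,8a-dimethyl-1-oxo-3-(propan-2-yl)-1,2,3,3a,4,5,8,8a-octahydroazulen-4-yl 4-hydroxybenzoate | CC1=CC[C@@]2(C)C(=O)C[C@@](O)(C(C)C)[C@@H]2[C@@H](OC(=O)c2ccc(O)cc2)C1 | target

Total step count: 14. Longest linear sequence: 14 steps (1 to 27); compounds 7, 8, 15 and 24 enter as bought reagents.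

Steps most likely to fail

The ring closure of step 11 is the main risk. Oxidative addition may occur while C–C reductive elimination from the medium-ring palladacycle stays slow, so that protodebromination, intermolecular coupling or base-induced loss of the C3 silyloxy group overtake cyclisation. The fallback sets out from 19 and removes the free base from the coupling. The kinetic enolate is trapped with Me3SiCl (LiHMDS, THF, −78 °C) and the trimethylsilyl enol ether F1 is isolated. F1 is then heated with PdCl2[P(o-tol)3]2 and Bu3SnF in toluene at high dilution. Fluoride converts it into the tributyltin enolate F2, a neutral nucleophile that transmetalates to the alkenylpalladium bromide and closes the same C5–C6 bond. The fallback comes back to the route at 22.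

The isopropyl addition of step 8 may fail because the secondary organometallic enolises the hindered C3 ketone (with β-elimination that opens the dioxolane) or reduces it by β-hydride transfer instead of adding. The fallback sets out from 14 and uses a flatter sp2 nucleophile that has no transferable β-hydrogen: isopropenylmagnesium bromide premixed with anhydrous CeCl3 in THF at −78 °C should give the isopropenyl carbinol F3 with the same facial preference. Diimide, generated from 2-nitrobenzenesulfonylhydrazide and Et3N in CH2Cl2, then saturates the 1,1-disubstituted alkene and spares the trisubstituted bromoalkene and the sulfur atoms. The fallback comes back to the route at 17.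

In step 4 the one-pot allylation may lose out to proton transfer between the alkylated ketone and unreacted enolate, which is followed by β-elimination of silanolate, or the hindered tetrasubstituted enolate may react sluggishly in the crude anion mixture. The fallback sets out from 6 and 9 and separates the two bond formations. After the conjugate addition, enolate 10 is quenched with Me3SiCl and the trimethylsilyl enol ether F4 is isolated and purified. MeLi in THF at 0 °C then regenerates 10 free of excess base and dithiane, and HMPA and 8 are added at −78 °C. The fallback comes back to the route at 11.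

Further compounds
F1 | step 11 | trimethylsilyl enol ether of 19 (terminal, at the acetyl group) | C/C(Br)=C/C[C@@]1(C)C2(OCCO2)C[C@@](O[Si](CC)(CC)CC)(C(C)C)[C@@H]1C(=C)O[Si](C)(C)C
F2 | step 11 | tributyltin enolate of 19 (terminal, not isolated) | C/C(Br)=C/C[C@@]1(C)C2(OCCO2)C[C@@](O[Si](CC)(CC)CC)(C(C)C)[C@@H]1C(=C)O[Sn](CCCC)(CCCC)CCCC
F3 | step 8 | (7S,8R,9R)-9-[(2Z)-3-bromobut-2-en-1-yl]-9-methyl-8-(2-methyl-1,3-dithian-2-yl)-7-(prop-1-en-2-yl)-1,4-dioxaspiro[4.4]nonan-7-ol | C/C(Br)=C/C[C@@]1(C)C2(OCCO2)C[C@@](O)(C(C)=C)[C@@H]1C3(C)SCCCS3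
F4 | step 4 | trimethylsilyl enol ether of enolate 10 | C[Si](C)(C)OC1=C(C)[C@@H](C2(C)SCCCS2)[C@H](O[Si](C)(C)C(C)(C)C)C1
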